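**Plan**
- Numbering: ring A C1 (CH2O-palmitoyl), C2 (O-aryl), C3 (OH), C5 (OMe); ring B C1' (ether O), C3' (OH), C5' (CH3). Ring B is a 3-aryloxy-5-methylphenol, the pattern a vinylketene and an ynol ether assemble, so the crowded diaryl ether can start as an unhindered O–C(sp) bond.
- Retrosynthesis: cut the benzylic CH2–O bond of the palmitate, then take ring B apart at C2'–C3', C1'–C6' and C3'–C4' (3-methylcyclobutenone plus a ring A ethynyl ether), then cut O–C1' (phenol plus trichloroethylene) and the C3–O bond (bromination and hydroxylation of 2-hydroxy-5-methoxybenzaldehyde).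
- Forward: ring A is bought and receives its C3 oxygen, a MOM group, the ethynyl ether and a silyl-protected CH2OH; ring B is then grown on the alkyne; the palmitoyl chain is joined afterwards by Mitsunobu esterification, and the MOM group leaves last.
- Stereochemistry: the target has no stereocentre and no stereogenic double bond; the E geometry of the dichlorovinyl ether and the stereocentre of the cyclobutenone adduct are transient.

Key step: step 10

Remark on the chemistry: the benzylic oxygen is carried through the benzannulation as a TBS ether and esterified afterwards. A free benzylic hydroxyl or acid chloride conditions beside the acid-labile ynol ether would invite cyclization or hydration. The silyl ether also allows a mild basic treatment that returns any ketene-acylated phenol to the product.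

**Step 1**
Reactants: 1 2-hydroxy-5-methoxybenzaldehyde
Product: 2 3-bromo-2-hydroxy-5-methoxybenzaldehyde
Conditions: Br2 (1.05 equiv), NaOAc, AcOH, rt
Reagents that add atoms: bromine, BrBr
Why: Electrophilic aromatic bromination is steered by the free phenol to its only open ortho position C3 (the para position carries the methoxy group and C3 is also meta to the deactivating aldehyde), while the acetate buffer takes up HBr.

**Step 2**
Reactants: 2 3-bromo-2-hydroxy-5-methoxybenzaldehyde
Product: 3 2,3-dihydroxy-5-methoxybenzaldehyde
Conditions: NaOH (aq), Cu powder (cat.), reflux, N2; then HCl to pH 2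
Reagents that add atoms: sodium hydroxide, [Na+].[OH-]
Why: Copper-mediated Ullmann-type hydroxylation of an ortho-bromophenolate in hot aqueous alkali is the classical route from bromo-hydroxybenzaldehydes to the catechol aldehydes, and conjugation with the phenolate shields the aldehyde from Cannizzaro disproportionation.

**Step 3**
Reactants: 3 2,3-dihydroxy-5-methoxybenzaldehyde
Product: 4 2-hydroxy-5-methoxy-3-(methoxymethoxy)benzaldehyde
Conditions: NaH (2.2 equiv), THF/DMF, 0 °C; MOMCl (1.0 equiv), 0 °C → rt; aq NH4Cl
Reagents that add atoms: chloromethyl methyl ether (MOMCl), COCCl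
Why: Williamson-type O-alkylation of the dianion is regioselective because the C2 phenoxide is a chelated vinylogous carboxylate conjugated to the aldehyde, so the more basic C3 phenoxide takes the single equivalent of electrophile.

**Step 4**
Reactants: 4 2-hydroxy-5-methoxy-3-(methoxymethoxy)benzaldehyde; 5 trichloroethylene
Product: 7 2-{[(E)-1,2-dichloroethenyl]oxy}-5-methoxy-3-(methoxymethoxy)benzaldehyde, via dichloroacetylene 6 (not isolated)
Conditions: K2CO3, DMF, 70 °C (closed flask)
Reagents that add atoms: none
Why: Base-induced dehydrochlorination of trichloroethylene gives dichloroacetylene 6, to which the phenoxide adds in anti fashion (O-vinylation by elimination–addition), the established route to aryl (E)-1,2-dichlorovinyl ethers, whose E geometry follows from the anti addition and is erased later.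

**Step 5**
Reactants: 7 2-{[(E)-1,2-dichloroethenyl]oxy}-5-methoxy-3-(methoxymethoxy)benzaldehyde
Product: 8 (2-{[(E)-1,2-dichloroethenyl]oxy}-5-methoxy-3-(methoxymethoxy)phenyl)methanol
Conditions: NaBH4, MeOH/THF, 0 °C
Reagents that add atoms: none
Why: Borohydride reduction of the aryl aldehyde is fast at 0 °C and leaves the dichlorovinyl ether and the MOM acetal untouched.

**Step 6**
Reactants: 8 (2-{[(E)-1,2-dichloroethenyl]oxy}-5-methoxy-3-(methoxymethoxy)phenyl)methanol
Product: 9 tert-butyl[(2-{[(E)-1,2-dichloroethenyl]oxy}-5-methoxy-3-(methoxymethoxy)phenyl)methoxy]dimethylsilane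
Conditions: TBSCl, imidazole, CH2Cl2, rt
Reagents that add atoms: tert-butyldimethylsilyl chloride (TBSCl), CC(C)(C)[Si](C)(C)Cl
Why: Imidazole-promoted silylation of a primary benzylic alcohol gives an ether that withstands n-BuLi, ketene chemistry and mild base.

**Step 7**
Reactants: 9 tert-butyl[(2-{[(E)-1,2-dichloroethenyl]oxy}-5-methoxy-3-(methoxymethoxy)phenyl)methoxy]dimethylsilane
Product: 12 tert-butyl{[2-(ethynyloxy)-5-methoxy-3-(methoxymethoxy)phenyl]methoxy}dimethylsilane, via chloroalkynyl ether 10 (not isolated), via lithium acetylide 11 (not isolated)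
Conditions: n-BuLi (2.5 equiv), Et2O, −78 → −40 °C; MeOH, −78 °C; used promptly
Reagents that add atoms: none
Why: In the established dichlorovinyl ether to ynol ether sequence, vinylic deprotonation and β-elimination of LiCl give chloroalkyne 10, chlorine–lithium exchange gives acetylide 11 and cold protonation gives the terminal aryl ynol ether, with the silyl ether and the acetal inert to n-BuLi at −78 °C.

**Step 8**
Reactants: 13 propyne; 14 trichloroacetyl chloride
Product: 16 4,4-dichloro-3-methylcyclobut-2-en-1-one, via dichloroketene 15 (not isolated)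
Conditions: Zn(Cu) couple, Et2O/DME, 0 °C → rt (sealed flask)
Reagents that add atoms: none
Why: Dichloroketene 15, formed by zinc dechlorination of the acid chloride, undergoes the well-known (2+2) cycloaddition with terminal alkynes, the terminal alkyne carbon bonding to the ketene carbonyl carbon so that the methyl group sits at C3.

**Step 9**
Reactants: 16 4,4-dichloro-3-methylcyclobut-2-en-1-one
Product: 18 3-methylcyclobut-2-en-1-one, via monochlorocyclobutenone 17 (not isolated)
Conditions: Zn dust, AcOH, TMEDA, EtOH, 0 °C → rt; handled as a solution (volatile)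
Reagents that add atoms: none
Why: Zinc reduction of the α,α-dichloro ketone through zinc enolates removes both chlorines stepwise, and the TMEDA/AcOH buffer keeps the sensitive cyclobutenone intact, as in the standard preparation of 3-alkylcyclobutenones.

**Step 10**
Reactants: 12 tert-butyl{[2-(ethynyloxy)-5-methoxy-3-(methoxymethoxy)phenyl]methoxy}dimethylsilane; 18 3-methylcyclobut-2-en-1-one
Product: 23 3-[2-({[tert-butyl(dimethyl)silyl]oxy}methyl)-4-methoxy-6-(methoxymethoxy)phenoxy]-5-methylphenol, via vinylketene 19 (not isolated), via cyclobutenone adduct 20 (not isolated), via dienylketene 21 (not isolated), via cyclohexadienone 22 (not isolated)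
Conditions: 18 (1.3 equiv), toluene, sealed tube, 80 °C then 110 °C; then K2CO3, MeOH, rt
Reagents that add atoms: none
Why: At 80 °C cyclobutenone 18 opens by a 4π electrocyclic reaction to vinylketene 19, which adds the electron-rich triple bond of 12 in a (2+2) cycloaddition: the nucleophilic terminal alkyne carbon (C2') bonds to the ketene carbonyl carbon (C3') and the aryloxy-bearing carbon (C1') bonds to the ketene α-carbon (C6'), giving cyclobutenone 20. A second 4π opening of 20 gives dienylketene 21, and ring B is closed by a thermal disrotatory 6π electrocyclization that forms C3'–C4' to give dienone 22, which tautomerizes to phenol 23. The closest known reaction type is the Danheiser benzannulation of cyclobutenones with alkoxy- and siloxyacetylenes, which delivers 5-substituted resorcinol monoethers of exactly this pattern. No stereocentre is created, and the one in 20 is erased on ring opening. The step needs regioselectivity, secured by the polarization of the ynol ether (aryloxy ends meta to the new hydroxyl) and by the fixed position of the methyl group in 18; it also needs chemoselectivity for the ketene, secured by the absence of any free hydroxyl in 12 and of any β-hydrogen on the aryl oxygen substituent that could open a retro-ene path. Any aryl ester formed when product phenol intercepts 19 should be returned to 23 by the K2CO3/MeOH treatment, which the silyl ether and the MOM acetal tolerate.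

**Step 11**
Reactants: 23 3-[2-({[tert-butyl(dimethyl)silyl]oxy}methyl)-4-methoxy-6-(methoxymethoxy)phenoxy]-5-methylphenol
Product: 24 3-[2-(hydroxymethyl)-4-methoxy-6-(methoxymethoxy)phenoxy]-5-methylphenol
Conditions: TBAF (Bu4NF), THF, 0 °C → rt
Reagents that add atoms: none
Why: Fluoride-driven Si–O cleavage of the primary TBS ether (desilylation through the strong Si–F bond) proceeds without touching the MOM acetal, the diaryl ether or the free phenol.

**Step 12**
Reactants: 24 3-[2-(hydroxymethyl)-4-methoxy-6-(methoxymethoxy)phenoxy]-5-methylphenol; 25 palmitic acid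
Product: 26 [2-(3-hydroxy-5-methylphenoxy)-5-methoxy-3-(methoxymethoxy)phenyl]methyl hexadecanoate
Conditions: PPh3, DIAD, THF, 0 °C → rt
Reagents that add atoms: none
Why: Mitsunobu esterification activates only the aliphatic benzylic hydroxyl as its alkoxyphosphonium ion and takes the carboxylic acid, far more acidic than the phenol, as the pronucleophile, which is the known basis for chemoselective esterification of phenolic alcohols with fatty acids.

**Step 13**
Reactants: 26 [2-(3-hydroxy-5-methylphenoxy)-5-methoxy-3-(methoxymethoxy)phenyl]methyl hexadecanoate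
Product: 27 betaethrin H, [3-hydroxy-2-(3-hydroxy-5-methylphenoxy)-5-methoxyphenyl]methyl hexadecanoate
Conditions: ZnBr2, n-PrSH, CH2Cl2, 0 °C, short reaction time
Reagents that add atoms: none
Why: Lewis acid-assisted cleavage of the aryl MOM acetal is fast at 0 °C, the thiol captures the methoxymethyl cation so that the electron-rich ring B is not alkylated, and the anhydrous non-nucleophilic medium spares the benzylic palmitate.

**Compound list**
1 | 2-hydroxy-5-methoxybenzaldehyde | COc1ccc(O)c(C=O)c1 | starting material
2 | 3-bromo-2-hydroxy-5-methoxybenzaldehyde | COc1cc(Br)c(O)c(C=O)c1 | intermediate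
3 | 2,3-dihydroxy-5-methoxybenzaldehyde | COc1cc(O)c(O)c(C=O)c1 | intermediate
4 | 2-hydroxy-5-methoxy-3-(methoxymethoxy)benzaldehyde | COCOc1cc(OC)cc(C=O)c1O | intermediate
5 | trichloroethylene | ClC=C(Cl)Cl | starting material
6 | dichloroacetylene (formed in the flask, not isolated) | ClC#CCl | intermediate
7 | 2-{[(E)-1,2-dichloroethenyl]oxy}-5-methoxy-3-(methoxymethoxy)benzaldehyde | Cl/C=C(/Cl)Oc1c(C=O)cc(OC)cc1OCOC | intermediate
8 | (2-{[(E)-1,2-dichloroethenyl]oxy}-5-methoxy-3-(methoxymethoxy)phenyl)methanol | Cl/C=C(/Cl)Oc1c(CO)cc(OC)cc1OCOC | intermediate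
9 | tert-butyl[(2-{[(E)-1,2-dichloroethenyl]oxy}-5-methoxy-3-(methoxymethoxy)phenyl)methoxy]dimethylsilane | Cl/C=C(/Cl)Oc1c(CO[Si](C)(C)C(C)(C)C)cc(OC)cc1OCOC | intermediate
10 | tert-butyl({2-[(chloroethynyl)oxy]-5-methoxy-3-(methoxymethoxy)phenyl}methoxy)dimethylsilane (not isolated) | ClC#COc1c(CO[Si](C)(C)C(C)(C)C)cc(OC)cc1OCOC | intermediate
11 | lithium acetylide of 12, lithium {[2-({[tert-butyl(dimethyl)silyl]oxy}methyl)-4-methoxy-6-(methoxymethoxy)phenoxy]ethynide} (not isolated) | [Li]C#COc1c(CO[Si](C)(C)C(C)(C)C)cc(OC)cc1OCOC | intermediate
12 | tert-butyl{[2-(ethynyloxy)-5-methoxy-3-(methoxymethoxy)phenyl]methoxy}dimethylsilane | C#COc1c(CO[Si](C)(C)C(C)(C)C)cc(OC)cc1OCOC | intermediate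
13 | propyne | CC#C | starting material
14 | trichloroacetyl chloride | ClC(=O)C(Cl)(Cl)Cl | starting material
15 | dichloroketene (formed in the flask, not isolated) | ClC(Cl)=C=O | intermediate
16 | 4,4-dichloro-3-methylcyclobut-2-en-1-one | CC1=CC(=O)C1(Cl)Cl | intermediate
17 | 4-chloro-3-methylcyclobut-2-en-1-one (racemic, not isolated) | CC1=CC(=O)C1Cl | intermediate
18 | 3-methylcyclobut-2-en-1-one | CC1=CC(=O)C1 | intermediate
19 | 3-methylbuta-1,3-dien-1-one, the vinylketene (not isolated) | C=C(C)C=C=O | intermediate
20 | 3-[2-({[tert-butyl(dimethyl)silyl]oxy}methyl)-4-methoxy-6-(methoxymethoxy)phenoxy]-4-(prop-1-en-2-yl)cyclobut-2-en-1-one (racemic, not isolated) | O=C1C=C(Oc2c(CO[Si](C)(C)C(C)(C)C)cc(OC)cc2OCOC)C1C(C)=C | intermediate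
21 | (3E)-3-[2-({[tert-butyl(dimethyl)silyl]oxy}methyl)-4-methoxy-6-(methoxymethoxy)phenoxy]-5-methylhexa-1,3,5-trien-1-one (not isolated) | O=C=C/C(Oc1c(CO[Si](C)(C)C(C)(C)C)cc(OC)cc1OCOC)=C\C(C)=C | intermediate
22 | 3-[2-({[tert-butyl(dimethyl)silyl]oxy}methyl)-4-methoxy-6-(methoxymethoxy)phenoxy]-5-methylcyclohexa-2,4-dien-1-one (not isolated) | O=C1C=C(Oc2c(CO[Si](C)(C)C(C)(C)C)cc(OC)cc2OCOC)C=C(C)C1 | intermediate
23 | 3-[2-({[tert-butyl(dimethyl)silyl]oxy}methyl)-4-methoxy-6-(methoxymethoxy)phenoxy]-5-methylphenol | Cc1cc(O)cc(Oc2c(CO[Si](C)(C)C(C)(C)C)cc(OC)cc2OCOC)c1 | intermediate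
24 | 3-[2-(hydroxymethyl)-4-methoxy-6-(methoxymethoxy)phenoxy]-5-methylphenol | Cc1cc(O)cc(Oc2c(CO)cc(OC)cc2OCOC)c1 | intermediate
25 | palmitic acid (hexadecanoic acid) | CCCCCCCCCCCCCCCC(=O)O | starting material
26 | [2-(3-hydroxy-5-methylphenoxy)-5-methoxy-3-(methoxymethoxy)phenyl]methyl hexadecanoate (betaethrin H C3-O-methoxymethyl ether) | CCCCCCCCCCCCCCCC(=O)OCc1cc(OC)cc(OCOC)c1Oc1cc(C)cc(O)c1 | intermediate
27 | betaethrin H, [3-hydroxy-2-(3-hydroxy-5-methylphenoxy)-5-methoxyphenyl]methyl hexadecanoate | CCCCCCCCCCCCCCCC(=O)OCc1cc(OC)cc(O)c1Oc1cc(C)cc(O)c1 | target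

**Step count**
Total: 13 steps. Longest linear sequence: 11 steps (steps 1–7 and 10–13); the cyclobutenone branch (steps 8 and 9) joins at step 10.

**Steps most likely to fail**

1. Step 10. The aryl ynol ether may oligomerize or be consumed by the product phenol before it is captured by the vinylketene, which only forms once the cyclobutenone opens near 80 °C. The fallback sets out from 12 and comes back at 23. The same vinylketene 19 would be generated at room temperature by photochemical Wolff rearrangement of 1-diazo-3-methylbut-3-en-2-one F1, itself obtainable by diazo transfer to commercial 3-methylbut-3-en-2-one. Irradiation of F1 in 1,2-dichloroethane in the presence of 12 should give cyclobutenone adduct 20 without heating the ynol ether. Warming the solution of the more robust 20 to 80 °C should then complete the 4π opening, 6π closure and tautomerization to 23. This diazo ketone variant of the benzannulation is known chemistry and separates ketene generation from the temperature the ynol ether has to bear.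

2. Step 7. The terminal ynol ether may be lost by hydration or oligomerization during the quench, chromatography and storage. The fallback sets out from 9 and comes back at 12. The lithiation is run as before, but acetylide 11 is quenched with chlorotrimethylsilane to give the C-silylated ynol ether tert-butyl{[5-methoxy-3-(methoxymethoxy)-2-{[(trimethylsilyl)ethynyl]oxy}phenyl]methoxy}dimethylsilane F2, which should tolerate purification and storage. Protodesilylation of the alkynylsilane with K2CO3 in MeOH at 0 °C immediately before the benzannulation then releases 12, which goes straight into step 10.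

3. Step 12. The benzylic alkoxyphosphonium ion may alkylate the ring B phenol in competition with the carboxylate, giving benzyl aryl ether oligomers. The fallback sets out from 24 and comes back at 26. Both hydroxyls are acylated with palmitoyl chloride (Et3N, DMAP, CH2Cl2) to the bis-ester 3-{2-[(hexadecanoyloxy)methyl]-4-methoxy-6-(methoxymethoxy)phenoxy}-5-methylphenyl hexadecanoate F3. The more electrophilic aryl ester is then cleaved selectively by aminolysis with pyrrolidine in CH2Cl2 at 0 °C, which leaves the benzylic alkyl ester and gives 26.

**Further compounds**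
F1 | step 10 | 1-diazo-3-methylbut-3-en-2-one | C=C(C)C(=O)C=[N+]=[N-]
F2 | step 7 | tert-butyl{[5-methoxy-3-(methoxymethoxy)-2-{[(trimethylsilyl)ethynyl]oxy}phenyl]methoxy}dimethylsilane | C[Si](C)(C)C#COc1c(CO[Si](C)(C)C(C)(C)C)cc(OC)cc1OCOC
F3 | step 12 | 3-{2-[(hexadecanoyloxy)methyl]-4-methoxy-6-(methoxymethoxy)phenoxy}-5-methylphenyl hexadecanoate | CCCCCCCCCCCCCCCC(=O)OCc1cc(OC)cc(OCOC)c1Oc1cc(C)cc(OC(=O)CCCCCCCCCCCCCCC)c1
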